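## Analysis of the target

The target is a bis-decalin. Two trans-fused 4,4,10-trimethyldecalin units (rings A/B and rings A'/B') are joined from C9 to C9' by the two-carbon bridge C11–C12. Each half has four stereocentres of the same sense: the 3β-hydroxyl, the 5α-hydrogen, the 10β-methyl and the 9α-hydrogen, so that the bridge is equatorial and cis to the angular methyl group. Within a half these centres are tied to each other by the trans ring fusion. The halves differ only at C8, an exocyclic methylene on the unprimed side and a ketone on the primed side, so the molecule is a desymmetrised C2-symmetric 8,8'-dione. The sensitive groups are the 1,1-disubstituted alkene (acid-induced migration, and reduction under hydrogenation) and the C8' ketone with its enolisable neighbour C9', which holds the bridge in the thermodynamically preferred equatorial position. The hard points are the crowded array C4 (quaternary), C5, C10 (quaternary), C9 with its 1,3-diaxial methyl groups, the union of two neopentyl-like C9 positions, and telling two nearly identical halves apart. The plan rests on one feature: in each half rings A and B share the C5–C10 bond, and C8 lies next to C9, which carries a bridge carbon. That is the pattern left when an enal C9=C10, whose formyl carbon is the bridge carbon, adds across a 1-oxygenated diene C5=C6–C7=C8 tethered through C1–C4, so one cycloadduct can serve both halves.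

## Retrosynthetic reasoning

**27 to 25.** Cleaving the two O–Si bonds of 26 gives 27. Cutting the C8=CH2 bond of 26 leads to the symmetrical dione 25. The methylene group would not survive the hydrogenation that saturates the bridge and the ring alkenes, so it has to be introduced last. Because the two ketones of 25 are equivalent, the forward step is a mono-olefination under statistical control with recycling of 25.

**25 to 22.** Dione 25 is traced through diol 24 and the saturated tetrasilyl ether 23 to triene 22 by changes of oxidation level only. The forward steps must free C8 and C8' while C3 and C3' stay protected. This is why the ring-B oxygens carry triethylsilyl groups and the C3 oxygens the more robust tert-butyldimethylsilyl groups.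

**22 to 17.** The C11=C12 bond of 22 is cut into sulfone 20 and aldehyde 17. The cut is symmetrical: 20 derives from 17 through alcohol 18 and sulfide 19, so a single cycloadduct supplies both halves, and its formyl carbon becomes C11 in one half and C12 in the other. The geometry of the new alkene does not matter, since it is hydrogenated.

**17 to 16 (key disconnection).** The bonds C5'–C10' and C8'–C9' of 17 are cut together. No other pair of bonds opens both rings at once while leaving an acyclic precursor with a single stereocentre. The forward cycloaddition of 16 must close rings A' and B', set C5', C8', C9' and C10', and leave oxygen on C8' and the formyl group on C9'.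

**16 to 13.** The formyl group of the dienophile is taken back through allylic alcohol 15 to ester 14. The dienophile carbonyl is kept as an ester while the diene is built: a free allylic alcohol would be silylated, and a second enal would compete in the γ-deprotonation. The siloxydiene of 14 comes from enal 13 by enolisation towards C5' and O-silylation.

**13 to 11 and 12.** The C6'=C7' bond of 13 is cut by cross-metathesis into the terminal alkene 11 and crotonaldehyde 12. The trisubstituted, electron-poor enoate of 11 is inert to the catalyst, so neither ring closure nor a second metathesis can interfere.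

**11 to 8 and 9.** The C9'=C10' bond is cut by a Horner–Wadsworth–Emmons disconnection into methyl ketone 8 and phosphonate 9 (used as its anion 10). The forward step must place the ester trans to the chain.

**8 to 1 and 2.** Ketone 8 is traced through ketal 7, carbinol 6, ketone 5 and racemic carbinol 4 to aldehyde 1 and bromide 2 (used as Grignard reagent 3); the C2'–C3' bond is cut. Aldehyde 1 already holds the gem-dimethyl carbon C4' and the allyl group that becomes C5' and C6'. C3', the only stereocentre of the acyclic series, is set by catalyst-controlled reduction of 5.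

## Alternatives that were turned down

**Alternative 1: ring A annulated onto ring B after conjugate addition.**
- Disconnection: the bridge bond C9–C11 and the ring-A bonds C1–C10 and C4–C5 of the methylene half.
- Forward key step: the vinyl decalin A3 (a complete keto half with C8' as a benzyl ether) is hydrozirconated. The alkylzirconium adds under copper catalysis with a chiral phosphoramidite to C9 of enone ketal A2. The enolate is trapped at C10 by the α-silyl vinyl ketone A4, and aldol condensation gives the tricyclic enone A1.
- For it: the route is convergent, C9 is set by the catalyst, and the halves are distinct from the start (ketal against benzyl ether), so no statistical step is needed. On this point it is stronger than the chosen plan.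
- Against it: A3 still requires a full decalin synthesis of its own. The three-component step puts a bulky β-branched alkyl group and then a quaternary centre on adjacent carbons, and trapping so hindered an enolate with a vinyl ketone is unreliable. A1 still lacks the gem-dimethyl group, the C5 hydrogen and the C3 alcohol, so reductive methylation, ketone reduction, ketal removal, methylenation and debenzylation follow; the debenzylation conflicts with the methylene group.
- Comparison: the chosen cycloaddition sets four stereocentres and two rings of a half in one step and uses the product twice. It pays with one statistical olefination but is clearly shorter.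

**Alternative 2: acetylene as a two-carbon linchpin.**
- Disconnection: C9–C11 and C12–C9', leading to two molecules of decalone A6.
- Forward key step: ethynylmagnesium bromide A7 adds to the C9 ketone of A6 to give the propargylic alcohol A8. The acetylide of A8, after transmetalation to cerium, adds to a second molecule of A6 and gives the diol A5.
- For it: the union is very short, uses the C2 symmetry fully and relies on robust carbonyl additions. On convergence and on the ease of the fragment union it is stronger than the Julia–Kocienski step of the chosen route.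
- Against it: A6 has no functional group at C8. After the union both C9 and C9' are tertiary carbinols, so the oxygen must be removed with control of the C9 hydrogen, and oxygen must then be brought to C8 and C8' by dehydration and hydration-type steps on a hindered enyne. A6 itself needs a separate enantioselective decalin synthesis, and the statistical desymmetrisation remains.
- Comparison: the chosen cycloaddition delivers the C8 oxygen and the C9 bridge carbon in the correct relationship directly.

**Alternative 3: gold-catalysed Conia-ene closure of ring B.**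
- Disconnection: the C8–C9 bond of the methylene half.
- Forward key step: the seco ester A10 is converted into its silyl ketene acetal A11. A11 attacks the gold-activated terminal alkyne through C9 in a 6-exo-dig closure and gives ester A9, with the exocyclic methylene already in place.
- For it: the methylene group is made directly and without statistics, under mild catalytic conditions. On the differentiation of the halves it is stronger than the chosen plan.
- Against it: it makes only one half. A10 already contains ring A with C5 and the quaternary C10, so it must come from a pre-formed decalin or a separate ring-A synthesis. The keto half needs another route. The union at C11–C12 can no longer pass through an alkene that is hydrogenated. Closure of a simple ester ketene acetal onto an alkyne is less secure than with 1,3-dicarbonyl nucleophiles.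
- Comparison: the chosen plan obtains both halves from one adduct and so needs about half the number of operations.

Key step: step 11

Remark on the chemistry: each decalin half is numbered 1–10 as in a drimane unit, unprimed for the methylene half and primed for the keto half; C11 and C12 are the bridge carbons, and monomeric intermediates carry primed locants until the halves are joined.

## Route

Step 1
Reactants: 1 2,2-dimethylpent-4-enal; 2 2-(2-bromoethyl)-2-methyl-1,3-dioxolane
Product: 4 rac-4,4-dimethyl-1-(2-methyl-1,3-dioxolan-2-yl)hept-6-en-3-ol, via Grignard reagent 3 (not isolated)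
Conditions: Mg, THF, 25 °C; then 1, 0 °C → rt; aq. NH4Cl
Reagents that add atoms: none
Why: Grignard formation below 30 °C (the ketal-bearing reagent is thermally labile) and 1,2-addition to a non-enolisable α-quaternary aldehyde form C2'–C3'; the carbinol is racemic because its centre is reset in steps 2 and 3.

Step 2
Reactants: 4 rac-4,4-dimethyl-1-(2-methyl-1,3-dioxolan-2-yl)hept-6-en-3-ol
Product: 5 4,4-dimethyl-1-(2-methyl-1,3-dioxolan-2-yl)hept-6-en-3-one
Conditions: Dess–Martin periodinane, NaHCO3, CH2Cl2, 0 °C → rt
Reagents that add atoms: none
Why: Dess–Martin oxidation of a hindered secondary alcohol; the bicarbonate buffer protects the ketal and the alkene is inert.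

Step 3
Reactants: 5 4,4-dimethyl-1-(2-methyl-1,3-dioxolan-2-yl)hept-6-en-3-one
Product: 6 (3S)-4,4-dimethyl-1-(2-methyl-1,3-dioxolan-2-yl)hept-6-en-3-ol
Conditions: (R)-2-methyl-CBS-oxazaborolidine (15 mol %), catecholborane, toluene, −78 → −40 °C; MeOH, then aq. NaOH
Reagents that add atoms: none
Why: Corey–Bakshi–Shibata reduction; the tert-alkyl group acts as the large and the primary chain as the small substituent, so the (R)-catalyst should deliver hydride to the face that gives the (S)-carbinol (C3'), and catecholborane is chosen because it does not hydroborate the terminal alkene at low temperature.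

Step 4
Reactants: 6 (3S)-4,4-dimethyl-1-(2-methyl-1,3-dioxolan-2-yl)hept-6-en-3-ol
Product: 7 tert-butyl{[(3S)-4,4-dimethyl-1-(2-methyl-1,3-dioxolan-2-yl)hept-6-en-3-yl]oxy}dimethylsilane
Conditions: TBSOTf, 2,6-lutidine, CH2Cl2, −78 → 0 °C
Reagents that add atoms: tert-butyldimethylsilyl triflate, CC(C)(C)[Si](C)(C)OS(=O)(=O)C(F)(F)F
Why: Silylation of a neopentyl secondary alcohol needs the silyl triflate; the lutidine buffer keeps the ketal intact.

Step 5
Reactants: 7 tert-butyl{[(3S)-4,4-dimethyl-1-(2-methyl-1,3-dioxolan-2-yl)hept-6-en-3-yl]oxy}dimethylsilane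
Product: 8 (5S)-5-[(tert-butyldimethylsilyl)oxy]-6,6-dimethylnon-8-en-2-one
Conditions: PPTS (cat.), acetone/H2O, 50 °C
Reagents that add atoms: water, O
Why: Mild acid-catalysed ketal hydrolysis; the hindered secondary silyl ether is stable to pyridinium tosylate.

Step 6
Reactants: 8 (5S)-5-[(tert-butyldimethylsilyl)oxy]-6,6-dimethylnon-8-en-2-one; 9 triethyl phosphonoacetate
Product: 11 ethyl (2E,6S)-6-[(tert-butyldimethylsilyl)oxy]-3,7,7-trimethyldeca-2,9-dienoate, via sodium phosphonate carbanion 10 (not isolated)
Conditions: NaH, 9, THF, 0 °C; then 8, 0 °C → reflux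
Reagents that add atoms: none
Why: Horner–Wadsworth–Emmons olefination of a methyl ketone forms C9'=C10'; the stabilised phosphonate should favour the (E)-enoate with the ester trans to the longer chain, and the minor geometric isomer is removed by chromatography.

Step 7
Reactants: 11 ethyl (2E,6S)-6-[(tert-butyldimethylsilyl)oxy]-3,7,7-trimethyldeca-2,9-dienoate; 12 crotonaldehyde
Product: 13 ethyl (2E,6S,9E)-6-[(tert-butyldimethylsilyl)oxy]-3,7,7-trimethyl-11-oxoundeca-2,9-dienoate
Conditions: 12 (excess), second-generation Grubbs catalyst (H2IMes)(PCy3)Cl2Ru=CHPh (5 mol %), CH2Cl2, 40 °C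
Reagents that add atoms: none
Why: Olefin cross-metathesis of the terminal alkene with an enal partner forms C6'=C7' as the (E)-enal with loss of propene; the trisubstituted electron-poor enoate does not engage the catalyst, so ring closure onto it is not expected.

Step 8
Reactants: 13 ethyl (2E,6S,9E)-6-[(tert-butyldimethylsilyl)oxy]-3,7,7-trimethyl-11-oxoundeca-2,9-dienoate
Product: 14 ethyl (2E,6S,8E,10E)-6-[(tert-butyldimethylsilyl)oxy]-3,7,7-trimethyl-11-[(triethylsilyl)oxy]undeca-2,8,10-trienoate
Conditions: TESOTf, Et3N, Et2O, −78 → 0 °C; filtration through Et3N-deactivated silica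
Reagents that add atoms: triethylsilyl triflate, CC[Si](CC)(CC)OS(=O)(=O)C(F)(F)F
Why: Soft enolisation: O-silylation of the formyl group makes the γ-hydrogens at C5' acidic enough for triethylamine, the s-trans enal should give the (E) enol ether at C7'=C8', the quaternary C4' enforces (E) at C5'=C6', and the ester is not enolised under these conditions.

Step 9
Reactants: 14 ethyl (2E,6S,8E,10E)-6-[(tert-butyldimethylsilyl)oxy]-3,7,7-trimethyl-11-[(triethylsilyl)oxy]undeca-2,8,10-trienoate
Product: 15 (2E,6S,8E,10E)-6-[(tert-butyldimethylsilyl)oxy]-3,7,7-trimethyl-11-[(triethylsilyl)oxy]undeca-2,8,10-trien-1-ol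
Conditions: i-Bu2AlH, CH2Cl2, −78 °C; aq. potassium sodium tartrate
Reagents that add atoms: none
Why: 1,2-Reduction of the enoate by the aluminium hydride at low temperature; silyl enol ethers are inert to hydride and the neutral tartrate work-up spares the dienol ether.

Step 10
Reactants: 15 (2E,6S,8E,10E)-6-[(tert-butyldimethylsilyl)oxy]-3,7,7-trimethyl-11-[(triethylsilyl)oxy]undeca-2,8,10-trien-1-ol
Product: 16 (2E,6S,8E,10E)-6-[(tert-butyldimethylsilyl)oxy]-3,7,7-trimethyl-11-[(triethylsilyl)oxy]undeca-2,8,10-trienal
Conditions: MnO2 (activated, excess), CH2Cl2, rt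
Reagents that add atoms: none
Why: Allylic oxidation with MnO2 is heterogeneous and neutral, selective for the allylic alcohol, and should preserve both the (E)-enal geometry and the silyl dienol ether.

Step 11
Reactants: 16 (2E,6S,8E,10E)-6-[(tert-butyldimethylsilyl)oxy]-3,7,7-trimethyl-11-[(triethylsilyl)oxy]undeca-2,8,10-trienal
Product: 17 (1R,2S,4aR,6S,8aS)-6-[(tert-butyldimethylsilyl)oxy]-5,5,8a-trimethyl-2-[(triethylsilyl)oxy]-1,2,4a,5,6,7,8,8a-octahydronaphthalene-1-carbaldehyde (3'β-silyloxy, 5'α-H, 8'β-silyloxy, 9'β-formyl, 10'β-methyl)
Conditions: toluene (0.01 M), BHT (cat.), N,O-bis(trimethylsilyl)acetamide (cat.), base-washed sealed tube, 150 °C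
Reagents that add atoms: none
Why: This is an intramolecular Diels–Alder reaction of a 1,7,9-decatriene with a terminally activated (E)-dienophile, the closest known class; it is concerted and asynchronous, the HOMO of the 1-siloxydiene (largest coefficient at C5') meeting the LUMO of the enal (largest coefficient at C10'). Ring A' closes through the four-carbon tether C1'–C4' by formation of C5'–C10' with the tether in a chair, and ring B' is the new cyclohexene made by both new bonds, C5'–C10' and C8'–C9', with the alkene left at C6'=C7'. C5' and C10' (trans ring fusion) are set by the endo transition state, in which the formyl group lies under the diene and, for an (E)-enal, the tether carbon C1' is anti to C4'. Their sense relative to C3' comes from the chair tether, which keeps the C3' silyl ether equatorial, whereas addition to the other diene face would force it axial. C9' follows from suprafacial addition to the (E)-enal (formyl cis to the C10' methyl) and C8' from the (E) geometry of C7'=C8' (siloxy group cis to C4'). The step needs endo over exo addition and one diene face over the other; secondary overlap of the formyl group supports the first and the equatorial C3' substituent the second, while the gem-dimethyl group at C4' favours the folded conformer and, having no hydrogen, rules out [1,5]-hydrogen shifts of the diene. The C8' configuration is erased by the later oxidation and C9' already holds its substituent in the equatorial position, so only the ring fusion and its relation to C3' have to come out right.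

Step 12
Reactants: 17 the cycloadduct aldehyde of step 11
Product: 18 the primary alcohol of 17 (CH2OH at C9 in place of CHO; 3β-OTBS, 5α-H, 8β-OTES, 9α-H, 10β-CH3, alkene at C6=C7)
Conditions: NaBH4, EtOH, −20 → 0 °C
Reagents that add atoms: none
Why: Borohydride reduction of the aldehyde; the low temperature should prevent silyl migration and β-elimination, and no stereocentre is touched.

Step 13
Reactants: 18 the primary alcohol of 17
Product: 19 the 1-phenyl-1H-tetrazol-5-yl sulfide of 18 (C11–S bond; stereocentres as in 18)
Conditions: 1-phenyl-1H-tetrazole-5-thiol, PPh3, DIAD, THF, 0 °C → rt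
Reagents that add atoms: 1-phenyl-1H-tetrazole-5-thiol, Sc1nnnn1-c1ccccc1
Why: Mitsunobu thioetherification by SN2 displacement at the primary carbon with an acidic heteroaryl thiol; the silyl ethers and the alkene are unaffected.

Step 14
Reactants: 19 the 1-phenyl-1H-tetrazol-5-yl sulfide
Product: 20 the 1-phenyl-1H-tetrazol-5-yl sulfone (C11–SO2; stereocentres as in 18)
Conditions: (NH4)6Mo7O24·4H2O (cat.), 30% H2O2, EtOH, 0 °C → rt
Reagents that add atoms: hydrogen peroxide, OO
Why: Molybdate-catalysed peroxide oxidation of sulfide to sulfone; an isolated cis-alkene without a directing hydroxyl group is not epoxidised and the hindered secondary silyl ethers should survive the short exposure.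

Step 15
Reactants: 20 the 1-phenyl-1H-tetrazol-5-yl sulfone; 17 the cycloadduct aldehyde
Product: 22 (E)-1,2-bis[3β-(tert-butyldimethylsilyloxy)-8β-(triethylsilyloxy)-4,4,10-trimethyl-trans-Δ6-octalin-9β-yl]ethene (C2-symmetric triene), via potassium sulfonyl carbanion 21 (not isolated)
Conditions: KN(SiMe3)2, DME, −78 °C; then 17, −78 °C → rt; aq. NH4Cl
Reagents that add atoms: none
Why: Julia–Kocienski olefination: addition of the sulfonyl carbanion to the aldehyde, Smiles rearrangement and loss of sulfur dioxide and the tetrazolone form C11=C12; the alkene geometry is irrelevant because it is hydrogenated next, and brief pre-metalation with immediate addition of the aldehyde should limit its enolisation.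

Step 16
Reactants: 22 the C2-symmetric triene
Product: 23 1,2-bis[3β-(tert-butyldimethylsilyloxy)-8β-(triethylsilyloxy)-4,4,10-trimethyl-trans-decalin-9β-yl]ethane
Conditions: H2 (3 atm), 5% Pt/C, EtOAc, rt
Reagents that add atoms: none
Why: Heterogeneous hydrogenation of three disubstituted alkenes creates no stereocentre; platinum in a non-protic solvent is chosen over palladium to avoid hydrogenolysis of the allylic C–O bonds and alkene migration.

Step 17
Reactants: 23 the saturated tetrasilyl ether
Product: 24 the 8β,8'β-diol with both 3β-tert-butyldimethylsilyl ethers retained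
Conditions: HF·pyridine, pyridine, THF, 0 °C → rt
Reagents that add atoms: none
Why: Selective desilylation: a secondary triethylsilyl ether is cleaved by buffered fluoride far faster than a neopentyl secondary tert-butyldimethylsilyl ether.

Step 18
Reactants: 24 the 8β,8'β-diol
Product: 25 the C2-symmetric 8,8'-dione bis(tert-butyldimethylsilyl) ether
Conditions: Dess–Martin periodinane, NaHCO3, CH2Cl2, rt
Reagents that add atoms: none
Why: Dess–Martin oxidation of two axial secondary alcohols; C9 and C9' become enolisable but already hold the bridge equatorial, the thermodynamically preferred arrangement.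

Step 19
Reactants: 25 the 8,8'-dione
Product: 26 the 8-methylene-8'-ketone bis(tert-butyldimethylsilyl) ether (target skeleton, both hydroxyls silylated)
Conditions: Ph3PCH3Br, KOt-Bu (about one equivalent of ylide), THF, 0 → 40 °C; recovered 25 recycled
Reagents that add atoms: methyltriphenylphosphonium bromide, C[P+](c1ccccc1)(c1ccccc1)c1ccccc1.[Br-]
Why: Wittig methylenation; the two ketones are remote and react independently, so the mono-olefin should form under statistical control beside recovered dione and some bis-olefin, and C9 stays in its preferred configuration under the basic conditions.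

Step 20
Reactants: 26 the 8-methylene-8'-ketone bis(tert-butyldimethylsilyl) ether
Product: 27 26-nor-8-oxo-α-onocerin
Conditions: Bu4NF, THF, 60 °C
Reagents that add atoms: none
Why: Fluoride cleavage of the two hindered silyl ethers; non-acidic conditions spare the exocyclic alkene, and the ketone α-centre is already in its stable configuration.

## Compound list

1 | 2,2-dimethylpent-4-enal | C=CCC(C)(C)C=O | starting material
2 | 2-(2-bromoethyl)-2-methyl-1,3-dioxolane | CC1(CCBr)OCCO1 | starting material
3 | [2-(2-methyl-1,3-dioxolan-2-yl)ethyl]magnesium bromide | CC1(CC[Mg]Br)OCCO1 | intermediate (not isolated)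
4 | rac-4,4-dimethyl-1-(2-methyl-1,3-dioxolan-2-yl)hept-6-en-3-ol | CC1(CCC(O)C(C)(C)CC=C)OCCO1 | intermediate
5 | 4,4-dimethyl-1-(2-methyl-1,3-dioxolan-2-yl)hept-6-en-3-one | CC1(CCC(=O)C(C)(C)CC=C)OCCO1 | intermediate
6 | (3S)-4,4-dimethyl-1-(2-methyl-1,3-dioxolan-2-yl)hept-6-en-3-ol | CC1(CC[C@H](O)C(C)(C)CC=C)OCCO1 | intermediate
7 | tert-butyl{[(3S)-4,4-dimethyl-1-(2-methyl-1,3-dioxolan-2-yl)hept-6-en-3-yl]oxy}dimethylsilane | CC1(CC[C@H](O[Si](C)(C)C(C)(C)C)C(C)(C)CC=C)OCCO1 | intermediate
8 | (5S)-5-[(tert-butyldimethylsilyl)oxy]-6,6-dimethylnon-8-en-2-one | CC(=O)CC[C@H](O[Si](C)(C)C(C)(C)C)C(C)(C)CC=C | intermediate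
9 | triethyl phosphonoacetate | CCOC(=O)CP(=O)(OCC)OCC | starting material
10 | sodium salt of the triethyl phosphonoacetate carbanion | CCOC(=O)[CH-]P(=O)(OCC)OCC.[Na+] | intermediate (not isolated)
11 | ethyl (2E,6S)-6-[(tert-butyldimethylsilyl)oxy]-3,7,7-trimethyldeca-2,9-dienoate | CCOC(=O)/C=C(C)/CC[C@H](O[Si](C)(C)C(C)(C)C)C(C)(C)CC=C | intermediate
12 | crotonaldehyde, (E)-but-2-enal | C/C=C/C=O | starting material
13 | ethyl (2E,6S,9E)-6-[(tert-butyldimethylsilyl)oxy]-3,7,7-trimethyl-11-oxoundeca-2,9-dienoate | CCOC(=O)/C=C(C)/CC[C@H](O[Si](C)(C)C(C)(C)C)C(C)(C)C/C=C/C=O | intermediate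
14 | ethyl (2E,6S,8E,10E)-6-[(tert-butyldimethylsilyl)oxy]-3,7,7-trimethyl-11-[(triethylsilyl)oxy]undeca-2,8,10-trienoate | CCOC(=O)/C=C(C)/CC[C@H](O[Si](C)(C)C(C)(C)C)C(C)(C)/C=C/C=C/O[Si](CC)(CC)CC | intermediate
15 | (2E,6S,8E,10E)-6-[(tert-butyldimethylsilyl)oxy]-3,7,7-trimethyl-11-[(triethylsilyl)oxy]undeca-2,8,10-trien-1-ol | OC/C=C(C)/CC[C@H](O[Si](C)(C)C(C)(C)C)C(C)(C)/C=C/C=C/O[Si](CC)(CC)CC | intermediate
16 | (2E,6S,8E,10E)-6-[(tert-butyldimethylsilyl)oxy]-3,7,7-trimethyl-11-[(triethylsilyl)oxy]undeca-2,8,10-trienal | O=C/C=C(C)/CC[C@H](O[Si](C)(C)C(C)(C)C)C(C)(C)/C=C/C=C/O[Si](CC)(CC)CC | intermediate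
17 | (1R,2S,4aR,6S,8aS)-6-[(tert-butyldimethylsilyl)oxy]-5,5,8a-trimethyl-2-[(triethylsilyl)oxy]-1,2,4a,5,6,7,8,8a-octahydronaphthalene-1-carbaldehyde | O=C[C@H]1[C@@H](O[Si](CC)(CC)CC)C=C[C@H]2C(C)(C)[C@@H](O[Si](C)(C)C(C)(C)C)CC[C@]12C | intermediate
18 | primary alcohol of 17 (CH2OH at C9) | OC[C@H]1[C@@H](O[Si](CC)(CC)CC)C=C[C@H]2C(C)(C)[C@@H](O[Si](C)(C)C(C)(C)C)CC[C@]12C | intermediate
19 | 1-phenyl-1H-tetrazol-5-yl sulfide of 18 | c1ccc(cc1)-n1nnnc1SC[C@H]1[C@@H](O[Si](CC)(CC)CC)C=C[C@H]2C(C)(C)[C@@H](O[Si](C)(C)C(C)(C)C)CC[C@]12C | intermediate
20 | 1-phenyl-1H-tetrazol-5-yl sulfone | c1ccc(cc1)-n1nnnc1S(=O)(=O)C[C@H]1[C@@H](O[Si](CC)(CC)CC)C=C[C@H]2C(C)(C)[C@@H](O[Si](C)(C)C(C)(C)C)CC[C@]12C | intermediate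
21 | potassium salt of the α-sulfonyl carbanion of 20 | c1ccc(cc1)-n1nnnc1S(=O)(=O)[CH-][C@H]1[C@@H](O[Si](CC)(CC)CC)C=C[C@H]2C(C)(C)[C@@H](O[Si](C)(C)C(C)(C)C)CC[C@]12C.[K+] | intermediate (not isolated)
22 | (E)-1,2-bis[3β-(tert-butyldimethylsilyloxy)-8β-(triethylsilyloxy)-4,4,10-trimethyl-trans-Δ6-octalin-9β-yl]ethene | CC[Si](CC)(CC)O[C@H]1C=C[C@H]2C(C)(C)[C@@H](O[Si](C)(C)C(C)(C)C)CC[C@]2(C)[C@H]1/C=C/[C@H]1[C@@H](O[Si](CC)(CC)CC)C=C[C@H]2C(C)(C)[C@@H](O[Si](C)(C)C(C)(C)C)CC[C@]12C | intermediate
23 | 1,2-bis[3β-(tert-butyldimethylsilyloxy)-8β-(triethylsilyloxy)-4,4,10-trimethyl-trans-decalin-9β-yl]ethane | CC[Si](CC)(CC)O[C@H]1CC[C@H]2C(C)(C)[C@@H](O[Si](C)(C)C(C)(C)C)CC[C@]2(C)[C@H]1CC[C@H]1[C@@H](O[Si](CC)(CC)CC)CC[C@H]2C(C)(C)[C@@H](O[Si](C)(C)C(C)(C)C)CC[C@]12C | intermediate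
24 | 8β,8'β-diol, 3β,3'β-bis(tert-butyldimethylsilyl) ether | O[C@H]1CC[C@H]2C(C)(C)[C@@H](O[Si](C)(C)C(C)(C)C)CC[C@]2(C)[C@H]1CC[C@H]1[C@@H](O)CC[C@H]2C(C)(C)[C@@H](O[Si](C)(C)C(C)(C)C)CC[C@]12C | intermediate
25 | 8,8'-dione, 3β,3'β-bis(tert-butyldimethylsilyl) ether | O=C1CC[C@H]2C(C)(C)[C@@H](O[Si](C)(C)C(C)(C)C)CC[C@]2(C)[C@H]1CC[C@H]1C(=O)CC[C@H]2C(C)(C)[C@@H](O[Si](C)(C)C(C)(C)C)CC[C@]12C | intermediate
26 | 26-nor-8-oxo-α-onocerin bis(tert-butyldimethylsilyl) ether | C=C1CC[C@H]2C(C)(C)[C@@H](O[Si](C)(C)C(C)(C)C)CC[C@]2(C)[C@H]1CC[C@H]1C(=O)CC[C@H]2C(C)(C)[C@@H](O[Si](C)(C)C(C)(C)C)CC[C@]12C | intermediate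
27 | 26-nor-8-oxo-α-onocerin | C=C1CC[C@H]2C(C)(C)[C@@H](O)CC[C@]2(C)[C@H]1CC[C@H]1C(=O)CC[C@H]2C(C)(C)[C@@H](O)CC[C@]12C | target

## Step count and least certain steps

Total step count: 20. Longest linear sequence: 20 steps (steps 1–11 to the cycloadduct, steps 12–14 to the sulfone on part of it, steps 15–20 to the target).

**Step 11 (key step).**
- What may go wrong: slow closure, because C5'–C10' joins a neopentyl-type diene terminus to a fully substituted enal carbon. At the temperature then required, the (E)-enal can scramble its geometry through a [1,5]-hydrogen shift to the dienol, and the triethylsilyl dienol ether can be lost by adventitious protonation. Both would erode stereochemical fidelity and mass balance. Modest endo and facial preferences would add isomers that must be separated.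
- Fallback: it sets out from ester 14 and returns at alcohol 18. Ester 14 is cyclised before the two redox steps by heating in 1,2-dichlorobenzene with BHT at 180 °C. The enoate cannot isomerise through a dienol, tolerates the higher temperature and spares the dienol ether two manipulations. The same (E) geometry leads through the ester-endo transition state to the ester adduct F1. Reduction of F1 with i-Bu2AlH at −78 °C gives 18 directly. The part of 18 needed as aldehyde for step 15 is oxidised to 17 with SO3·pyridine, DMSO and i-Pr2NEt.

**Step 15.**
- What may go wrong: deprotonation of aldehyde 17 at C9' by the hindered carbanion 21 instead of addition, followed by β-elimination of the axial C8' silyloxy group. Both partners are neopentyl-like and the C9' hydrogen is antiperiplanar to the C8'–O bond.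
- Fallback: it sets out from 18 and returns at 23, using no base and no carbonyl partner. Alcohol 18 is converted with I2, PPh3 and imidazole into the primary iodide F2. Reductive homocoupling of F2 (NiCl2(dme) as divalent nickel precatalyst, 2,2':6',2''-terpyridine, Mn powder, DMF, 40 °C) forms the C11–C12 single bond directly and gives the dimer F3. Hydrogenation of the two ring alkenes of F3 over Pt/C gives 23.

**Step 19.**
- What may go wrong: the two carbonyl groups react independently, so over-olefination to the bis-methylene compound and enolisation of the hindered ketones by the ylide compete. Three products of similar polarity must then be separated.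
- Fallback: it sets out from 24 and returns at 26, moving the desymmetrisation to the alcohol stage where the components differ strongly in polarity. Diol 24 is oxidised with about one equivalent of Dess–Martin periodinane to the hydroxy ketone F4; recovered 24 is resubmitted and over-oxidised material is 25. The single ketone of F4 is methylenated to completion with excess Ph3P=CH2 to give the hydroxy alkene F5. Dess–Martin oxidation of F5 gives 26.

**Step 6.**
- What may go wrong: incomplete geometric control, because the methyl and methylene substituents of ketone 8 differ little in size. The wrong enoate isomer would later deliver the formyl group to the wrong face or the wrong ring fusion.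
- Fallback: it sets out from 8 and returns at 11 with the geometry fixed by syn addition. Ketone 8 is converted into the terminal alkyne F6 through its kinetic enol phosphate (LiN(i-Pr)2, ClP(O)(OEt)2, THF, −78 °C; then LiN(i-Pr)2, two equivalents). Zirconium-catalysed methylalumination of F6 (Me3Al, Cp2ZrCl2, CH2Cl2) places methyl and aluminium cis on the alkyne. Trapping the alkenylalane with ClCO2Et gives 11 as the (E)-isomer only.

## Further compounds

F1 | step 11 | ethyl ester analogue of cycloadduct 17 (CO2Et at C9 in place of CHO) | CCOC(=O)[C@H]1[C@@H](O[Si](CC)(CC)CC)C=C[C@H]2C(C)(C)[C@@H](O[Si](C)(C)C(C)(C)C)CC[C@]12C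
F2 | step 15 | primary iodide from 18 (CH2I at C9) | IC[C@H]1[C@@H](O[Si](CC)(CC)CC)C=C[C@H]2C(C)(C)[C@@H](O[Si](C)(C)C(C)(C)C)CC[C@]12C
F3 | step 15 | 1,2-bis[3β-(tert-butyldimethylsilyloxy)-8β-(triethylsilyloxy)-4,4,10-trimethyl-trans-Δ6-octalin-9β-yl]ethane | CC[Si](CC)(CC)O[C@H]1C=C[C@H]2C(C)(C)[C@@H](O[Si](C)(C)C(C)(C)C)CC[C@]2(C)[C@H]1CC[C@H]1[C@@H](O[Si](CC)(CC)CC)C=C[C@H]2C(C)(C)[C@@H](O[Si](C)(C)C(C)(C)C)CC[C@]12C
F4 | step 19 | 8-oxo-8'β-hydroxy compound, 3β,3'β-bis(tert-butyldimethylsilyl) ether | O=C1CC[C@H]2C(C)(C)[C@@H](O[Si](C)(C)C(C)(C)C)CC[C@]2(C)[C@H]1CC[C@H]1[C@@H](O)CC[C@H]2C(C)(C)[C@@H](O[Si](C)(C)C(C)(C)C)CC[C@]12C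
F5 | step 19 | 8-methylene-8'β-hydroxy compound, 3β,3'β-bis(tert-butyldimethylsilyl) ether | C=C1CC[C@H]2C(C)(C)[C@@H](O[Si](C)(C)C(C)(C)C)CC[C@]2(C)[C@H]1CC[C@H]1[C@@H](O)CC[C@H]2C(C)(C)[C@@H](O[Si](C)(C)C(C)(C)C)CC[C@]12C
F6 | step 6 | tert-butyl{[(5S)-6,6-dimethylnon-8-en-1-yn-5-yl]oxy}dimethylsilane | C#CCC[C@H](O[Si](C)(C)C(C)(C)C)C(C)(C)CC=C
A1 | alternative 1 | ring-A enone with ring-B ketal, linked through C9–C11 to the benzyl-protected keto-half decalin | O1CCOC12CCC3=C(C)C(=O)CC[C@]3(C)[C@H]2CC[C@H]1[C@H](OCc2ccccc2)CC[C@H]3C(C)(C)[C@@H](O[Si](C)(C)C(C)(C)C)CC[C@]13C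
A2 | alternative 1 | 7-methyl-1,4-dioxaspiro[4.5]dec-6-en-8-one | O=C1CCC2(OCCO2)C=C1C
A3 | alternative 1 | 9'-vinyl-8'-benzyloxy-3'β-(tert-butyldimethylsilyloxy)-4',4',10'-trimethyl-trans-decalin | C=C[C@H]1[C@H](OCc2ccccc2)CC[C@H]2C(C)(C)[C@@H](O[Si](C)(C)C(C)(C)C)CC[C@]12C
A4 | alternative 1 | 2-(trimethylsilyl)pent-1-en-3-one | CCC(=O)C(=C)[Si](C)(C)C
A5 | alternative 2 | C2-symmetric 1,2-bis[9-hydroxy-3β-(tert-butyldimethylsilyloxy)-4,4,10-trimethyl-trans-decalin-9-yl]ethyne | C1CC[C@H]2C(C)(C)[C@@H](O[Si](C)(C)C(C)(C)C)CC[C@]2(C)[C@]1(O)C#C[C@]1(O)CCC[C@H]2C(C)(C)[C@@H](O[Si](C)(C)C(C)(C)C)CC[C@]12C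
A6 | alternative 2 | 3β-(tert-butyldimethylsilyloxy)-4,4,10-trimethyl-trans-decalin-9-one | O=C1CCC[C@H]2C(C)(C)[C@@H](O[Si](C)(C)C(C)(C)C)CC[C@]12C
A7 | alternative 2 | ethynylmagnesium bromide | C#C[Mg]Br
A8 | alternative 2 | 9-ethynyl-9-hydroxy-3β-(tert-butyldimethylsilyloxy)-4,4,10-trimethyl-trans-decalin | C#C[C@]1(O)CCC[C@H]2C(C)(C)[C@@H](O[Si](C)(C)C(C)(C)C)CC[C@]12C
A9 | alternative 3 | methyl 3β-(tert-butyldimethylsilyloxy)-8-methylene-4,4,10-trimethyl-trans-decalin-9-carboxylate | C=C1CC[C@H]2C(C)(C)[C@@H](O[Si](C)(C)C(C)(C)C)CC[C@]2(C)[C@H]1C(=O)OC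
A10 | alternative 3 | methyl [2-(but-3-yn-1-yl)-4-(tert-butyldimethylsilyloxy)-1,3,3-trimethylcyclohexyl]acetate (ring-B seco ester) | C#CCC[C@H]1C(C)(C)[C@@H](O[Si](C)(C)C(C)(C)C)CC[C@]1(C)CC(=O)OC
A11 | alternative 3 | trimethylsilyl ketene acetal of A10 | C#CCC[C@H]1C(C)(C)[C@@H](O[Si](C)(C)C(C)(C)C)CC[C@]1(C)C=C(OC)O[Si](C)(C)C
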